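The numbers of this flask are invented; no experiment stands behind them.

The closed, stirred vessel held substrate alone at the start, a different charge in each flask, and I counted everything as fractions of that charge.

    substrate ⇌ target (K1 = 2.5, k1 = 0.24 /s)
    target ⇌ isomer of the product A (K2 = 0.86, k2 = 0.016 /s)
    isomer of the product A ⇌ isomer of the product B (K3 = 5.3, k3 = 0.088 /s)
    isomer of the product B ⇌ substrate (k4 = 0.23 /s)
    substrate ⇌ dormant form (K5 = 0.86, k5 = 0.26 /s)

| flask | substrate | time |
|---|---|---|
| oak | 0.30 mM | 12 s |
| elm | 0.50 mM | 12 s |
| ash | 0.80 mM | 12 s |

- "hardly changes" means that all values lie within two and a half points (for a concentration: within two and a half percent of the largest)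
- run time (oak): 12 s

- share of target in all that became target or isomer of the product A or isomer of the product B for oak, elm, ash, in this order
- how the row runs (rises all the way / falls all the way / rises, then falls / hardly changes / falls, then rises)

Every step has a single species on its left, so I expected the charge to drop out of each fraction and the row to run flat. The rest of my reckoning was a ladder of times. The closing step hid the fastest rate: run backwards, it took substrate to isomer of the product B at 2.62 /s. That pair relaxed with a half-life of 0.243 s, shorter than the 2.06 s of the substrate-target pair. On this rung target won 8.39 % of what left substrate for the isomers, which is the kinetic end of kinetic against thermodynamic control. The thermodynamic end was a share of 15.6 %.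

Next, within about 2.7 s, dormant form joined substrate and isomer of the product B in one pool, of which substrate was a fraction 7.54 %. Then came the rung that mattered. Target fell back at 0.0960 /s and was fed from the pool at 0.0181 /s, and I called the sum of these, 0.114 /s, the re-sorting rate: the rate at which the gap between the share and its thermodynamic end closes. Integrated, that gap shrinks exponentially. The target to isomer of the product A step, with a forward half-life of 43 s, lay on a lower rung, long against 12 s. Taking the gap to shrink at the re-sorting rate, I reckoned the share at 12 s as 0.138 in oak, 0.138 in elm and 0.138 in ash, so my verdict on the row was hardly changes.

The forecast gave 14 %, 14 % and 14 %, with the verdict hardly changes: “Every step is first order, so the share at a fixed time does not depend on the starting concentration”.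

The flasks gave 13.9 %, 13.9 % and 13.9 %, with the verdict hardly changes.

In oak the relaxation half-life of step 1 by itself was 2.06 s, short against 12 s, yet target over substrate stood at 2.10 at 12.0 s against a 2.5 for that step, while the half-life of the re-sorting rate, 6.08 s, was about half of that time, beside a slowest-mode half-life of 5.79 s. Reckoned at the re-sorting rate, a quarter of the starting gap was left at the asked time. The re-sorting rate holds no charge, so for ash, charged with 0.80 mM, it returns 0.138, and there the local order was 0. Target in ash stood at 12.3 % of the charge at 12.0 s and at 14.0 % at 120 s.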